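**Retrosynthetic overview**

- The carbocycle of the target, a 1-oxaspiro[4.4]non-7-en-6-one, is a 4-hydroxycyclopent-2-enone. Ketone C6, spiro C5 and carbinol C9 form an aldol (β-hydroxy ketone) array, and C6(=O)–C7(Me)=C8(Me) is a ring-opened 2,3-dimethylcyclopropenone. These two features make the key step possible.
- Key disconnection: C5–C6 and C8–C9 in one anionic (3+2) annulation. The enolate of a 2-acyloxolane (C5 = enolisable α-alkoxy carbon, C9 = its ketone carbon) is joined to dimethylcyclopropenone, driven by release of cyclopropene strain.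
- The acetyl group is carried as a (1S)-1-silyloxyethyl group from (S)-but-3-yn-2-ol. It steers C9 and C5 in the key step and is oxidised to the ketone in the last step.
- The oxolane ring is formed first (alkyne semihydrogenation, epoxidation, 5-exo cyclisation), the cyclopentenone ring second.
- The quaternary C2 comes from Sharpless epoxidation of natural phytol, reductive opening to the 1,3-diol, oxetane formation and acetylide opening.

Key step: step 10

Assumption: natural (2E,7R,11R)-phytol, (S)-but-3-yn-2-ol and 2,4-dibromopentan-3-one are taken as commercial; the ring-ether carbon C2 of the given structure is S (the spatial opposite of C2 in natural α-tocopherol), so it is built with L-(+)-tartrate and not taken from tocopherol.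

**Route**

Step 1
Reactants: 1 (2E,7R,11R)-3,7,11,15-tetramethylhexadec-2-en-1-ol (natural phytol)
Product: 2 [(2S,3S)-3-methyl-3-[(4R,8R)-4,8,12-trimethyltridecyl]oxiran-2-yl]methanol
Conditions: Ti(OiPr)4 (10 mol%), L-(+)-diethyl tartrate (12 mol%), t-BuOOH, 4 Å MS, CH2Cl2, −20 °C
Reagents that add atoms: tert-butyl hydroperoxide, CC(C)(C)OO
Why: Sharpless asymmetric epoxidation of an (E)-trisubstituted allylic alcohol; L-(+)-tartrate should deliver oxygen to the face that gives the (2S,3S)-epoxide, which fixes the future ring-ether carbon C2 of the target as S.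

Step 2
Reactants: 2 [(2S,3S)-3-methyl-3-[(4R,8R)-4,8,12-trimethyltridecyl]oxiran-2-yl]methanol
Product: 3 (3S,7R,11R)-3,7,11,15-tetramethylhexadecane-1,3-diol
Conditions: NaAlH2(OCH2CH2OMe)2, THF, 0 °C → rt; aq. Rochelle salt
Reagents that add atoms: none
Why: Regioselective reductive opening of a 2,3-epoxy alcohol, in which the alkoxide-bound aluminium hydride delivers hydride intramolecularly to C2 to give the 1,3-diol; the C3–O bond and hence the tertiary carbinol configuration are untouched.

Step 3
Reactants: 3 (3S,7R,11R)-3,7,11,15-tetramethylhexadecane-1,3-diol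
Product: 5 (2S)-2-methyl-2-[(4R,8R)-4,8,12-trimethyltridecyl]oxetane, via primary monotosylate 4 (not isolated)
Conditions: n-BuLi (1.0 equiv), THF, 0 °C; TsCl (1.0 equiv); n-BuLi (1.1 equiv), 0 → 60 °C
Reagents that add atoms: none
Why: One-pot selective tosylation of the primary hydroxyl followed by intramolecular Williamson etherification (4-exo-tet) by the tertiary alkoxide should give the 2,2-disubstituted oxetane with retention at the quaternary centre, whose C–O bond is not broken.

Step 4
Reactants: 6 (S)-but-3-yn-2-ol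
Product: 7 (S)-(but-3-yn-2-yloxy)tri(propan-2-yl)silane
Conditions: i-Pr3SiCl, imidazole, DMF, rt
Reagents that add atoms: triisopropylsilyl chloride, CC(C)[Si](Cl)(C(C)C)C(C)C
Why: Standard silylation of a secondary propargylic alcohol; the (S)-centre is carried unchanged as the temporary controller for the key step.

Step 5
Reactants: 7 (S)-(but-3-yn-2-yloxy)tri(propan-2-yl)silane; 5 (2S)-2-methyl-2-[(4R,8R)-4,8,12-trimethyltridecyl]oxetane
Product: 9 (2S,7S,11R,15R)-7,11,15,19-tetramethyl-2-[tri(propan-2-yl)silyloxy]icos-3-yn-7-ol, via lithium acetylide 8 (not isolated)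
Conditions: 7 (1.3 equiv), n-BuLi, THF, −78 °C; BF3·OEt2; then 5, −78 °C
Reagents that add atoms: none
Why: BF3-activated ring opening of an oxetane by a lithium acetylide (SN2 at the unsubstituted CH2) should give the bishomopropargylic tertiary alcohol with all carbons of the oxolane and the acetyl unit in place and both stereocentres untouched.

Step 6
Reactants: 9 (2S,7S,11R,15R)-7,11,15,19-tetramethyl-2-[tri(propan-2-yl)silyloxy]icos-3-yn-7-ol
Product: 10 (2S,3Z,7S,11R,15R)-7,11,15,19-tetramethyl-2-[tri(propan-2-yl)silyloxy]icos-3-en-7-ol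
Conditions: H2 (1 atm), Pd/CaCO3 poisoned with Pb(OAc)2 (Lindlar catalyst), quinoline, EtOAc, rt
Reagents that add atoms: none
Why: Lindlar semihydrogenation, in which syn delivery of hydrogen on the poisoned palladium surface gives the (Z)-alkene and stops there.

Step 7
Reactants: 10 (2S,3Z,7S,11R,15R)-7,11,15,19-tetramethyl-2-[tri(propan-2-yl)silyloxy]icos-3-en-7-ol
Product: 12 (2S)-1-[(5S)-5-methyl-5-[(4R,8R)-4,8,12-trimethyltridecyl]oxolan-2-yl]-2-[tri(propan-2-yl)silyloxy]propan-1-ol, via cis-epoxide 11 (not isolated)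
Conditions: m-CPBA, CH2Cl2, 0 °C → rt; then CSA (cat.), rt
Reagents that add atoms: meta-chloroperoxybenzoic acid, OOC(=O)c1cccc(Cl)c1
Why: Prilezhaev epoxidation followed by acid-catalysed 5-exo-tet opening of the epoxide by the tertiary alcohol (favoured over 6-endo by ring size and by the inductively deactivated carbon next to the silyloxy group) should close the oxolane; the two new stereocentres (oxolane C2 and the carbinol carbon) are not controlled because steps 8 and 10 erase both.

Step 8
Reactants: 12 (2S)-1-[(5S)-5-methyl-5-[(4R,8R)-4,8,12-trimethyltridecyl]oxolan-2-yl]-2-[tri(propan-2-yl)silyloxy]propan-1-ol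
Product: 13 (2S)-1-[(5S)-5-methyl-5-[(4R,8R)-4,8,12-trimethyltridecyl]oxolan-2-yl]-2-[tri(propan-2-yl)silyloxy]propan-1-one
Conditions: nPr4N[RuO4] (5 mol%), N-methylmorpholine N-oxide, 4 Å MS, CH2Cl2, rt
Reagents that add atoms: none
Why: Ley–Griffith oxidation of a secondary alcohol to the ketone under neutral conditions, which should leave the α-silyloxy stereocentre unepimerised.

Step 9
Reactants: 14 2,4-dibromopentan-3-one
Product: 16 2,3-dimethylcycloprop-2-en-1-one, via 2-bromo-2,3-dimethylcyclopropanone 15 (not isolated)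
Conditions: Et3N (2.2 equiv), CH2Cl2, 0 °C → rt
Reagents that add atoms: none
Why: Favorskii-type 1,3-dehydrobromination to the α-bromocyclopropanone followed by E2 loss of HBr, the established route from α,α'-dibromo ketones to cyclopropenones.

Step 10
Reactants: 13 (2S)-1-[(5S)-5-methyl-5-[(4R,8R)-4,8,12-trimethyltridecyl]oxolan-2-yl]-2-[tri(propan-2-yl)silyloxy]propan-1-one; 16 2,3-dimethylcycloprop-2-en-1-one
Product: 20 (2S,5R,9R)-9-hydroxy-2,7,8-trimethyl-9-[(1S)-1-[tri(propan-2-yl)silyloxy]ethyl]-2-[(4R,8R)-4,8,12-trimethyltridecyl]-1-oxaspiro[4.4]non-7-en-6-one, via potassium enolate 17 (not isolated), via cyclopropenolate aldolate 18 (not isolated), via ring-closed potassium alkoxide 19 (not isolated)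
Conditions: KH (1.2 equiv), 18-crown-6, THF, 0 °C; then 16, −78 → −30 °C; AcOH, −78 °C
Reagents that add atoms: none
Why: Proposed new method: the crown-ether-separated potassium enolate 17 should add through its α-carbon to the carbonyl carbon of 16 (aldol addition, forming C5–C6) to give cyclopropenolate 18, whose strained ring C–C bond then cleaves while the developing (Z)-vinyl carbanion at C8 adds to the neighbouring ketone (forming C8–C9), the whole being driven by loss of the roughly 50 kcal/mol strain of the cyclopropene; the closest known reaction types are the nucleophile-triggered opening of cyclopropenones at the carbonyl carbon to (Z)-acrylic derivatives, base-mediated formal (3+2) annulations of cyclopropenones with 1,3-dicarbonyl compounds, and the homoaldol opening of cyclopropanolates. The cyclopentenone ring closes in a 5-exo-trig mode (vinyl carbanion onto C=O), and the cis geometry inherited from the three-membered ring holds the carbanion within bonding distance of the ketone. Because the first aldol addition should be reversible, the two C5 epimers of 18 can equilibrate and both new stereocentres are fixed together in the irreversible ring-opening/ring-closing event. C9 is controlled by the adjacent (S)-silyloxy stereocentre (polar Felkin–Anh/Cornforth arrangement, the carbanion passing the C–H and not the methyl group), and C5 by the dipole-opposed alignment of the oxolane C–O bond and the ketone C=O under non-chelating conditions (K+ inside 18-crown-6), which places the ring oxygen trans to the new hydroxyl as in the target; the remote C2 centre is not relied on. The step needs regioselective enolisation at the oxolane methine (secured by the bulky, non-coordinating triisopropylsilyloxy group that shields the other α-hydrogen and by amine-free KH, which leaves no proton source for enolate equilibration or for quenching the carbanion) and attack at the cyclopropenone carbonyl carbon and not at its C=C bond (the site at which oxygen and nitrogen nucleophiles are known to open cyclopropenones).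

Step 11
Reactants: 20 (2S,5R,9R)-9-hydroxy-2,7,8-trimethyl-9-[(1S)-1-[tri(propan-2-yl)silyloxy]ethyl]-2-[(4R,8R)-4,8,12-trimethyltridecyl]-1-oxaspiro[4.4]non-7-en-6-one
Product: 21 (2S,5R,9R)-9-hydroxy-9-[(1S)-1-hydroxyethyl]-2,7,8-trimethyl-2-[(4R,8R)-4,8,12-trimethyltridecyl]-1-oxaspiro[4.4]non-7-en-6-one
Conditions: HF·pyridine, pyridine, THF, 0 → 40 °C
Reagents that add atoms: none
Why: Fluoride-driven Si–O cleavage under buffered, non-basic conditions, chosen so that the β-hydroxy ketone is not exposed to alkoxide-induced retro-aldol opening; no stereocentre is touched.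

Step 12
Reactants: 21 (2S,5R,9R)-9-hydroxy-9-[(1S)-1-hydroxyethyl]-2,7,8-trimethyl-2-[(4R,8R)-4,8,12-trimethyltridecyl]-1-oxaspiro[4.4]non-7-en-6-one
Product: 22 α-tocospiro A, (2S,5R,9S)-9-acetyl-9-hydroxy-2,7,8-trimethyl-2-[(4R,8R)-4,8,12-trimethyltridecyl]-1-oxaspiro[4.4]non-7-en-6-one
Conditions: IBX, EtOAc, 70 °C
Reagents that add atoms: none
Why: IBX oxidation of the secondary hydroxyl of a vicinal diol to the α-hydroxy methyl ketone, a reagent that should not cleave the glycol C–C bond; the temporary controlling stereocentre becomes the acetyl carbonyl, and the tertiary carbinol C9 keeps its configuration (its descriptor changes from R to S only through the priority change).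

**Compound list**

1 | natural phytol, (2E,7R,11R)-3,7,11,15-tetramethylhexadec-2-en-1-ol | OC/C=C(\C)CCC[C@H](C)CCC[C@H](C)CCCC(C)C | starting material
2 | [(2S,3S)-3-methyl-3-[(4R,8R)-4,8,12-trimethyltridecyl]oxiran-2-yl]methanol | OC[C@@H]1O[C@@]1(C)CCC[C@H](C)CCC[C@H](C)CCCC(C)C | intermediate
3 | (3S,7R,11R)-3,7,11,15-tetramethylhexadecane-1,3-diol | OCC[C@@](C)(O)CCC[C@H](C)CCC[C@H](C)CCCC(C)C | intermediate
4 | (3S,7R,11R)-3-hydroxy-3,7,11,15-tetramethylhexadecyl 4-methylbenzenesulfonate (primary monotosylate, not isolated) | Cc1ccc(cc1)S(=O)(=O)OCC[C@@](C)(O)CCC[C@H](C)CCC[C@H](C)CCCC(C)C | intermediate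
5 | (2S)-2-methyl-2-[(4R,8R)-4,8,12-trimethyltridecyl]oxetane | C[C@]1(CCC[C@H](C)CCC[C@H](C)CCCC(C)C)CCO1 | intermediate
6 | (S)-but-3-yn-2-ol | C[C@H](O)C#C | starting material
7 | (S)-(but-3-yn-2-yloxy)tri(propan-2-yl)silane | C[C@H](O[Si](C(C)C)(C(C)C)C(C)C)C#C | intermediate
8 | lithium acetylide of 7, [(3S)-3-[tri(propan-2-yl)silyloxy]but-1-yn-1-yl]lithium (not isolated) | C[C@H](O[Si](C(C)C)(C(C)C)C(C)C)C#C[Li] | intermediate
9 | (2S,7S,11R,15R)-7,11,15,19-tetramethyl-2-[tri(propan-2-yl)silyloxy]icos-3-yn-7-ol | C[C@H](O[Si](C(C)C)(C(C)C)C(C)C)C#CCC[C@@](C)(O)CCC[C@H](C)CCC[C@H](C)CCCC(C)C | intermediate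
10 | (2S,3Z,7S,11R,15R)-7,11,15,19-tetramethyl-2-[tri(propan-2-yl)silyloxy]icos-3-en-7-ol | C[C@H](O[Si](C(C)C)(C(C)C)C(C)C)/C=C\CC[C@@](C)(O)CCC[C@H](C)CCC[C@H](C)CCCC(C)C | intermediate
11 | cis-3,4-epoxide of 10 (both faces, not isolated) | C[C@H](O[Si](C(C)C)(C(C)C)C(C)C)C1OC1CC[C@@](C)(O)CCC[C@H](C)CCC[C@H](C)CCCC(C)C | intermediate
12 | (2S)-1-[(5S)-5-methyl-5-[(4R,8R)-4,8,12-trimethyltridecyl]oxolan-2-yl]-2-[tri(propan-2-yl)silyloxy]propan-1-ol (both configurations at oxolane C2 and at C1) | C[C@H](O[Si](C(C)C)(C(C)C)C(C)C)C(O)C1CC[C@](C)(CCC[C@H](C)CCC[C@H](C)CCCC(C)C)O1 | intermediate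
13 | (2S)-1-[(5S)-5-methyl-5-[(4R,8R)-4,8,12-trimethyltridecyl]oxolan-2-yl]-2-[tri(propan-2-yl)silyloxy]propan-1-one (both configurations at oxolane C2) | C[C@H](O[Si](C(C)C)(C(C)C)C(C)C)C(=O)C1CC[C@](C)(CCC[C@H](C)CCC[C@H](C)CCCC(C)C)O1 | intermediate
14 | 2,4-dibromopentan-3-one | CC(Br)C(=O)C(C)Br | starting material
15 | 2-bromo-2,3-dimethylcyclopropan-1-one (not isolated) | CC1C(=O)C1(C)Br | intermediate
16 | 2,3-dimethylcycloprop-2-en-1-one | CC1=C(C)C1=O | intermediate
17 | potassium enolate of 13, enolised at the oxolane carbon (not isolated) | C[C@H](O[Si](C(C)C)(C(C)C)C(C)C)C([O-])=C1CC[C@](C)(CCC[C@H](C)CCC[C@H](C)CCCC(C)C)O1.[K+] | intermediate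
18 | potassium 2,3-dimethyl-1-[2-acyl-oxolan-2-yl]cycloprop-2-en-1-olate, the aldol adduct of 17 and 16 (both configurations at the new quaternary carbon, not isolated) | C[C@H](O[Si](C(C)C)(C(C)C)C(C)C)C(=O)C1(C2([O-])C(C)=C2C)CC[C@](C)(CCC[C@H](C)CCC[C@H](C)CCCC(C)C)O1.[K+] | intermediate
19 | potassium alkoxide of 20 (not isolated) | C[C@H](O[Si](C(C)C)(C(C)C)C(C)C)[C@]1([O-])C(C)=C(C)C(=O)[C@@]12CC[C@](C)(CCC[C@H](C)CCC[C@H](C)CCCC(C)C)O2.[K+] | intermediate
20 | (2S,5R,9R)-9-hydroxy-2,7,8-trimethyl-9-[(1S)-1-[tri(propan-2-yl)silyloxy]ethyl]-2-[(4R,8R)-4,8,12-trimethyltridecyl]-1-oxaspiro[4.4]non-7-en-6-one | C[C@H](O[Si](C(C)C)(C(C)C)C(C)C)[C@]1(O)C(C)=C(C)C(=O)[C@@]12CC[C@](C)(CCC[C@H](C)CCC[C@H](C)CCCC(C)C)O2 | intermediate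
21 | (2S,5R,9R)-9-hydroxy-9-[(1S)-1-hydroxyethyl]-2,7,8-trimethyl-2-[(4R,8R)-4,8,12-trimethyltridecyl]-1-oxaspiro[4.4]non-7-en-6-one | C[C@H](O)[C@]1(O)C(C)=C(C)C(=O)[C@@]12CC[C@](C)(CCC[C@H](C)CCC[C@H](C)CCCC(C)C)O2 | intermediate
22 | α-tocospiro A, (2S,5R,9S)-9-acetyl-9-hydroxy-2,7,8-trimethyl-2-[(4R,8R)-4,8,12-trimethyltridecyl]-1-oxaspiro[4.4]non-7-en-6-one | CC(=O)[C@]1(O)C(C)=C(C)C(=O)[C@@]12CC[C@](C)(CCC[C@H](C)CCC[C@H](C)CCCC(C)C)O2 | target

**Step count and risks**

Total step count: 12. Longest linear sequence: 10 steps (steps 1–3, 5–8, 10–12, from phytol).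

Steps most likely to fail:

1. Step 10 (key step). The cyclopropenolate may fail to open and simply revert to enolate and cyclopropenone. The ketone may be deprotonated on the silyloxy side, with epimerisation of the controlling centre. The facial selectivity predicted by the transition-state model may turn out poor or reversed. Fallback (known chemistry, sets out from ketone 13 and comes back at 20): the lithium enolate of 13 (LiN(SiMe3)2, THF, −78 °C) would be added to (Z)-3-iodo-2-methylbut-2-enal (O=C\C(C)=C(C)/I) in an aldol reaction to give (2S)-1-[2-[(2Z)-1-hydroxy-3-iodo-2-methylbut-2-en-1-yl]-5-methyl-5-[(4R,8R)-4,8,12-trimethyltridecyl]oxolan-2-yl]-2-[tri(propan-2-yl)silyloxy]propan-1-one F1. Dess–Martin oxidation would give the non-enolisable 1,3-diketone (2Z)-3-iodo-2-methyl-1-[(5S)-5-methyl-2-[(2S)-2-[tri(propan-2-yl)silyloxy]propanoyl]-5-[(4R,8R)-4,8,12-trimethyltridecyl]oxolan-2-yl]but-2-en-1-one F2. An intramolecular Nozaki–Hiyama–Kishi reaction (CrCl2, catalytic NiCl2, DMF) of the vinyl iodide onto the α-silyloxy ketone would then close the cyclopentenone to 20; in this variant the spiro epimers would have to be separated by chromatography.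

2. Step 5. Lewis-acid ionisation of the oxetane at its quaternary carbon, with elimination or polymerisation, may outrun attack of the acetylide at the CH2 group. Fallback (sets out from diol 3 and comes back at 9): Appel iodination of the primary hydroxyl (I2, PPh3, imidazole) would give (3S,7R,11R)-1-iodo-3,7,11,15-tetramethylhexadecan-3-ol F3. Silylation of the tertiary hydroxyl (Et3SiOTf, 2,6-lutidine) would give triethyl[[(3S,7R,11R)-1-iodo-3,7,11,15-tetramethylhexadecan-3-yl]oxy]silane F4. SN2 alkylation of lithium acetylide 8 in THF/DMPU would give (2S,7S,11R,15R)-7,11,15,19-tetramethyl-7-(triethylsilyloxy)-2-[tri(propan-2-yl)silyloxy]icos-3-yne F5. Selective removal of the triethylsilyl group (PPTS, MeOH) would give 9.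

3. Step 7. The epoxide may open in the 6-endo sense, or acid may cause silyl migration or loss before the oxolane has closed. Fallback (sets out from alkynol 9, bypasses step 6 and comes back at 12): a 5-exo-dig hydroalkoxylation of the alkyne catalysed by monovalent gold ((Ph3P)AuCl/AgOTf, CH2Cl2) would give the exocyclic enol ether [(2S)-1-[(2Z,5S)-5-methyl-5-[(4R,8R)-4,8,12-trimethyltridecyl]oxolan-2-ylidene]propan-2-yl]oxy-tri(propan-2-yl)silane F6. Hydroboration–oxidation (BH3·THF; then NaOH, H2O2), with boron going to the carbon β to the ring oxygen, would give alcohol 12.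

**Further compounds**

F1 | step 10 | (2S)-1-[2-[(2Z)-1-hydroxy-3-iodo-2-methylbut-2-en-1-yl]-5-methyl-5-[(4R,8R)-4,8,12-trimethyltridecyl]oxolan-2-yl]-2-[tri(propan-2-yl)silyloxy]propan-1-one (5S; both configurations at oxolane C2 and at the carbinol carbon) | C[C@H](O[Si](C(C)C)(C(C)C)C(C)C)C(=O)C1(C(O)\C(C)=C(C)/I)CC[C@](C)(CCC[C@H](C)CCC[C@H](C)CCCC(C)C)O1
F2 | step 10 | (2Z)-3-iodo-2-methyl-1-[(5S)-5-methyl-2-[(2S)-2-[tri(propan-2-yl)silyloxy]propanoyl]-5-[(4R,8R)-4,8,12-trimethyltridecyl]oxolan-2-yl]but-2-en-1-one (both configurations at oxolane C2) | C[C@H](O[Si](C(C)C)(C(C)C)C(C)C)C(=O)C1(C(=O)\C(C)=C(C)/I)CC[C@](C)(CCC[C@H](C)CCC[C@H](C)CCCC(C)C)O1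
F3 | step 5 | (3S,7R,11R)-1-iodo-3,7,11,15-tetramethylhexadecan-3-ol | ICC[C@@](C)(O)CCC[C@H](C)CCC[C@H](C)CCCC(C)C
F4 | step 5 | triethyl[[(3S,7R,11R)-1-iodo-3,7,11,15-tetramethylhexadecan-3-yl]oxy]silane | ICC[C@@](C)(O[Si](CC)(CC)CC)CCC[C@H](C)CCC[C@H](C)CCCC(C)C
F5 | step 5 | (2S,7S,11R,15R)-7,11,15,19-tetramethyl-7-(triethylsilyloxy)-2-[tri(propan-2-yl)silyloxy]icos-3-yne | C[C@H](O[Si](C(C)C)(C(C)C)C(C)C)C#CCC[C@@](C)(O[Si](CC)(CC)CC)CCC[C@H](C)CCC[C@H](C)CCCC(C)C
F6 | step 7 | [(2S)-1-[(2Z,5S)-5-methyl-5-[(4R,8R)-4,8,12-trimethyltridecyl]oxolan-2-ylidene]propan-2-yl]oxy-tri(propan-2-yl)silane | C[C@H](O[Si](C(C)C)(C(C)C)C(C)C)/C=C1\O[C@@](C)(CCC[C@H](C)CCC[C@H](C)CCCC(C)C)CC1
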